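**Strategy.** The route rests on an intramolecular Diels–Alder disconnection of the hydrindene core (hexahydro-1H-indene numbering). The C6=C7 alkene with its flanking stereocentres C5, C4, C3a and C7a is a cyclohexene retron, and C1–C2–C3 of the cyclopentanone is a three-atom tether between diene terminus and dienophile. An open-chain tetraenal, made in the flask by Wittig olefination, should close the five-membered ring last (bond C3a–C7a), together with the cyclohexene (bond C4–C5), in one operation that sets four stereocentres, two of them quaternary. The precursor carries the ketone as a silyl ether and the acid as an aldehyde; its two trans-disposed methyl stereocentres steer the cycloaddition.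

Key step: step 12

Remark: 2-(triphenylphosphoranylidene)butanal is taken as not commercially available and is made in step 1; it is used in steps 7, 8 and 12. TBS = tert-butyldimethylsilyl. Bicyclic compounds use hexahydro-1H-indene numbering; open-chain compounds use the chain numbering of the name given.

Step 1
Reactants: 1 propyltriphenylphosphonium bromide; 2 ethyl formate
Product: 4 2-(triphenylphosphoranylidene)butanal, via propylidenetriphenylphosphorane 3 (not isolated)
Conditions: KOtBu (1.05 equiv), THF, 0 °C; then HCO2Et, 0 °C to 23 °C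
Reagents that add atoms: ethyl formate, CCOC=O
Why: Deprotonation gives the non-stabilised ylide, which is C-formylated by the formate ester and deprotonated again by the released ethoxide to the stabilised formyl ylide (acylation of a phosphonium ylide).

Step 2
Reactants: 5 methyl (R)-3-hydroxy-2-methylpropanoate; 6 tert-butyldimethylsilyl chloride
Product: 7 methyl (R)-3-[(tert-butyldimethylsilyl)oxy]-2-methylpropanoate
Conditions: imidazole, DMF, 23 °C
Reagents that add atoms: tert-butyldimethylsilyl chloride, CC(C)(C)[Si](C)(C)Cl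
Why: Silyl ether formation masks the primary hydroxyl and leaves the stereocentre untouched.

Step 3
Reactants: 7 methyl (R)-3-[(tert-butyldimethylsilyl)oxy]-2-methylpropanoate
Product: 9 (R)-3-[(tert-butyldimethylsilyl)oxy]-2-methylpropanal, via aluminium hemiacetal 8 (not isolated)
Conditions: iBu2AlH (1.05 equiv), CH2Cl2, −78 °C; then MeOH, aq. potassium sodium tartrate (KNaC4H4O6)
Reagents that add atoms: none
Why: At −78 °C the tetrahedral aluminium hemiacetal persists until the quench, so the ester should stop at the aldehyde (partial hydride reduction) without loss of the α-stereocentre.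

Step 4
Reactants: 9 (R)-3-[(tert-butyldimethylsilyl)oxy]-2-methylpropanal; 10 (Z)-crotylboronic acid pinacol ester
Product: 12 (2R,3S,4R)-1-[(tert-butyldimethylsilyl)oxy]-2,4-dimethylhex-5-en-3-ol, via pinacol borate ester 11 (not isolated)
Conditions: toluene (2 M), 23 °C, 48 h; then H2O
Reagents that add atoms: (Z)-crotylboronic acid pinacol ester, C/C=C\CB1OC(C)(C)C(C)(C)O1
Why: Crotylboration through a closed chair transition state (Zimmerman–Traxler type) turns the (Z)-geometry into the 3,4-syn relationship, and the anti-Felkin preference of (Z)-crotylboronates with α-methyl aldehydes (the Felkin–Anh arrangement suffers a syn-pentane clash between the crotyl methyl and the α-substituent) should set the 2,3-anti relationship, so both new centres are fixed by the existing one.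

Step 5
Reactants: 12 (2R,3S,4R)-1-[(tert-butyldimethylsilyl)oxy]-2,4-dimethylhex-5-en-3-ol; 13 tert-butyldimethylsilyl trifluoromethanesulfonate
Product: 14 bis-TBS ether of (2R,3S,4R)-2,4-dimethylhex-5-ene-1,3-diol
Conditions: 2,6-lutidine, CH2Cl2, −78 °C to 0 °C
Reagents that add atoms: tert-butyldimethylsilyl trifluoromethanesulfonate, CC(C)(C)[Si](C)(C)OS(=O)(=O)C(F)(F)F
Why: Silylation with the silyl triflate should protect the hindered secondary alcohol cleanly.

Step 6
Reactants: 14 bis-TBS ether of (2R,3S,4R)-2,4-dimethylhex-5-ene-1,3-diol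
Product: 16 (2S,3R,4R)-3,5-bis[(tert-butyldimethylsilyl)oxy]-2,4-dimethylpentanal, via ozonide 15 (not isolated)
Conditions: O3, CH2Cl2, −78 °C; then PPh3, −78 °C to 23 °C
Reagents that add atoms: ozone, [O-][O+]=O
Why: Ozonolysis with reductive work-up cleaves the only alkene to the aldehyde, the silyl ethers are inert, and the neutral work-up should spare the α-stereocentre.

Step 7
Reactants: 16 (2S,3R,4R)-3,5-bis[(tert-butyldimethylsilyl)oxy]-2,4-dimethylpentanal; 4 2-(triphenylphosphoranylidene)butanal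
Product: 17 (2E,4R,5S,6R)-5,7-bis[(tert-butyldimethylsilyl)oxy]-2-ethyl-4,6-dimethylhept-2-enal
Conditions: toluene, 90 °C
Reagents that add atoms: 2-(triphenylphosphoranylidene)butanal, CCC(C=O)=P(c1ccccc1)(c1ccccc1)c1ccccc1
Why: Wittig olefination with a stabilised α-substituted ylide should give the (E)-trisubstituted enal under neutral conditions that do not epimerise the α-centre.

Step 8
Reactants: 17 (2E,4R,5S,6R)-5,7-bis[(tert-butyldimethylsilyl)oxy]-2-ethyl-4,6-dimethylhept-2-enal; 4 2-(triphenylphosphoranylidene)butanal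
Product: 18 (2E,4E,6R,7S,8R)-7,9-bis[(tert-butyldimethylsilyl)oxy]-2,4-diethyl-6,8-dimethylnona-2,4-dienal
Conditions: 4 (excess), toluene, 110 °C
Reagents that add atoms: 2-(triphenylphosphoranylidene)butanal, CCC(C=O)=P(c1ccccc1)(c1ccccc1)c1ccccc1
Why: A second Wittig olefination of the less electrophilic enal needs excess ylide and a higher temperature and should again be (E)-selective, giving the (2E,4E)-dienal.

Step 9
Reactants: 18 (2E,4E,6R,7S,8R)-7,9-bis[(tert-butyldimethylsilyl)oxy]-2,4-diethyl-6,8-dimethylnona-2,4-dienal; 19 diethyl benzylphosphonate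
Product: 20 bis-TBS ether of (2R,3S,4R,5E,7E,9E)-6,8-diethyl-2,4-dimethyl-10-phenyldeca-5,7,9-triene-1,3-diol
Conditions: NaH, THF, 0 °C to 23 °C
Reagents that add atoms: diethyl benzylphosphonate, CCOP(=O)(Cc1ccccc1)OCC
Why: Horner–Wadsworth–Emmons olefination with the benzylphosphonate anion should deliver the (E)-styryl unit and complete the triene.

Step 10
Reactants: 20 bis-TBS ether of (2R,3S,4R,5E,7E,9E)-6,8-diethyl-2,4-dimethyl-10-phenyldeca-5,7,9-triene-1,3-diol
Product: 21 (2R,3S,4R,5E,7E,9E)-3-[(tert-butyldimethylsilyl)oxy]-6,8-diethyl-2,4-dimethyl-10-phenyldeca-5,7,9-trien-1-ol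
Conditions: HF·pyridine, pyridine, THF, 0 °C to 23 °C
Reagents that add atoms: none
Why: Buffered fluoride should cleave the unhindered primary silyl ether and leave the secondary one, which is shielded by two methyl-bearing neighbours (selective desilylation).

Step 11
Reactants: 21 (2R,3S,4R,5E,7E,9E)-3-[(tert-butyldimethylsilyl)oxy]-6,8-diethyl-2,4-dimethyl-10-phenyldeca-5,7,9-trien-1-ol
Product: 22 (2S,3S,4R,5E,7E,9E)-3-[(tert-butyldimethylsilyl)oxy]-6,8-diethyl-2,4-dimethyl-10-phenyldeca-5,7,9-trienal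
Conditions: Dess–Martin periodinane, CH2Cl2, 0 °C to 23 °C
Reagents that add atoms: none
Why: Dess–Martin oxidation is mild enough to give the α-chiral aldehyde without epimerisation or attack on the triene.

Step 12
Reactants: 22 (2S,3S,4R,5E,7E,9E)-3-[(tert-butyldimethylsilyl)oxy]-6,8-diethyl-2,4-dimethyl-10-phenyldeca-5,7,9-trienal; 4 2-(triphenylphosphoranylidene)butanal
Product: 24 (1R,2S,3R,3aS,4S,5R,7aS)-2-[(tert-butyldimethylsilyl)oxy]-4,5,7-triethyl-1,3-dimethyl-5-[(E)-2-phenylethenyl]-2,3,3a,4,5,7a-hexahydro-1H-indene-4-carbaldehyde, via tetraene enal 23 (not isolated)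
Conditions: 4 (1.1 equiv), 2,6-di-tert-butyl-4-methylphenol (cat.), toluene (0.1 M), 80 °C; then 110 °C
Reagents that add atoms: 2-(triphenylphosphoranylidene)butanal, CCC(C=O)=P(c1ccccc1)(c1ccccc1)c1ccccc1
Why: The stabilised ylide first converts aldehyde 22 into the (E)-2-ethyl enal 23 (Wittig olefination), whose electron-poor C2=C3 bond then adds suprafacially across the C7=C8–C9=C10 diene in a thermal, concerted but asynchronous intramolecular [4+2] cycloaddition (type 1 intramolecular Diels–Alder reaction of a 1,3,8-nonatriene; the closest known reaction type is the domino Wittig/Diels–Alder sequence). Bond C3–C7 closes the five-membered ring by joining the two ends of the three-atom tether C4–C5–C6 (fused mode, the tether becoming C3–C2–C1 of the hydrindene), and bond C2–C10 completes the cyclohexene as the second bond of the same [4+2] event. The (E)-dienophile geometry sets the cis relationship of H-3a and the 4-formyl group, and the (7E,9E)-diene geometry sets the cis relationship of H-7a and the 5-ethyl group. Endo/exo and facial selectivity are both controlled by allylic 1,3-strain: C4 and C6 of 23 each keep their hydrogen eclipsed with the neighbouring ethyl-substituted alkene, so each π-system is attacked anti to its methyl group, and because the two methyl groups are trans-disposed only the transition state with the formyl group endo and the tether exo satisfies both preferences, which gives the trans ring fusion and fixes C3a, C4, C5 and C7a relative to C1 and C3. The step needs chemoselectivity for ring closure over a second olefination of 23, which the near-stoichiometric amount of ylide and the unimolecular cycloaddition should secure.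

Step 13
Reactants: 24 (1R,2S,3R,3aS,4S,5R,7aS)-2-[(tert-butyldimethylsilyl)oxy]-4,5,7-triethyl-1,3-dimethyl-5-[(E)-2-phenylethenyl]-2,3,3a,4,5,7a-hexahydro-1H-indene-4-carbaldehyde
Product: 25 (1R,2S,3R,3aS,4S,5R,7aS)-4,5,7-triethyl-2-hydroxy-1,3-dimethyl-5-[(E)-2-phenylethenyl]-2,3,3a,4,5,7a-hexahydro-1H-indene-4-carbaldehyde
Conditions: HF (48% aq.), MeCN, 23 °C
Reagents that add atoms: none
Why: Acid-mediated desilylation removes the hindered secondary silyl ether, and the freed 2-hydroxyl is trans to C4 across the five-membered ring, so it cannot form a lactol with the formyl group.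

Step 14
Reactants: 25 (1R,2S,3R,3aS,4S,5R,7aS)-4,5,7-triethyl-2-hydroxy-1,3-dimethyl-5-[(E)-2-phenylethenyl]-2,3,3a,4,5,7a-hexahydro-1H-indene-4-carbaldehyde
Product: 27 norspiculoic acid A, via keto aldehyde 26 (not isolated)
Conditions: CrO3, H2SO4, H2O (Jones reagent), acetone, 0 °C
Reagents that add atoms: water, O (the second carboxyl oxygen enters through the aldehyde hydrate)
Why: Jones oxidation should convert the secondary alcohol into the ketone and the non-enolisable aldehyde, through its hydrate, into the carboxylic acid in one operation; the all-trans cyclopentanone is expected to be the thermodynamic arrangement, so the α-centres should not be at risk.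

**Compound list**

1 | propyltriphenylphosphonium bromide | CCC[P+](c1ccccc1)(c1ccccc1)c1ccccc1.[Br-] | starting material
2 | ethyl formate | CCOC=O | starting material
3 | propylidenetriphenylphosphorane | CCC=P(c1ccccc1)(c1ccccc1)c1ccccc1 | intermediate
4 | 2-(triphenylphosphoranylidene)butanal | CCC(C=O)=P(c1ccccc1)(c1ccccc1)c1ccccc1 | intermediate
5 | methyl (R)-3-hydroxy-2-methylpropanoate | COC(=O)[C@H](C)CO | starting material
6 | tert-butyldimethylsilyl chloride | CC(C)(C)[Si](C)(C)Cl | starting material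
7 | methyl (R)-3-[(tert-butyldimethylsilyl)oxy]-2-methylpropanoate | COC(=O)[C@H](C)CO[Si](C)(C)C(C)(C)C | intermediate
8 | diisobutylaluminium hemiacetal of 7 (hemiacetal carbon undefined) | COC(O[Al](CC(C)C)CC(C)C)[C@H](C)CO[Si](C)(C)C(C)(C)C | intermediate
9 | (R)-3-[(tert-butyldimethylsilyl)oxy]-2-methylpropanal | CC(C)(C)[Si](C)(C)OC[C@@H](C)C=O | intermediate
10 | (Z)-crotylboronic acid pinacol ester | C/C=C\CB1OC(C)(C)C(C)(C)O1 | starting material
11 | pinacol borate ester of 12 | CC(C)(C)[Si](C)(C)OC[C@@H](C)[C@@H](OB1OC(C)(C)C(C)(C)O1)[C@H](C)C=C | intermediate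
12 | (2R,3S,4R)-1-[(tert-butyldimethylsilyl)oxy]-2,4-dimethylhex-5-en-3-ol | CC(C)(C)[Si](C)(C)OC[C@@H](C)[C@@H](O)[C@H](C)C=C | intermediate
13 | tert-butyldimethylsilyl trifluoromethanesulfonate | CC(C)(C)[Si](C)(C)OS(=O)(=O)C(F)(F)F | starting material
14 | bis-TBS ether of (2R,3S,4R)-2,4-dimethylhex-5-ene-1,3-diol | CC(C)(C)[Si](C)(C)OC[C@@H](C)[C@@H](O[Si](C)(C)C(C)(C)C)[C@H](C)C=C | intermediate
15 | ozonide (1,2,4-trioxolane) of 14 | CC(C)(C)[Si](C)(C)OC[C@@H](C)[C@@H](O[Si](C)(C)C(C)(C)C)[C@H](C)C1OCOO1 | intermediate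
16 | (2S,3R,4R)-3,5-bis[(tert-butyldimethylsilyl)oxy]-2,4-dimethylpentanal | CC(C)(C)[Si](C)(C)OC[C@@H](C)[C@@H](O[Si](C)(C)C(C)(C)C)[C@H](C)C=O | intermediate
17 | (2E,4R,5S,6R)-5,7-bis[(tert-butyldimethylsilyl)oxy]-2-ethyl-4,6-dimethylhept-2-enal | CC(C)(C)[Si](C)(C)OC[C@@H](C)[C@@H](O[Si](C)(C)C(C)(C)C)[C@H](C)/C=C(\CC)C=O | intermediate
18 | (2E,4E,6R,7S,8R)-7,9-bis[(tert-butyldimethylsilyl)oxy]-2,4-diethyl-6,8-dimethylnona-2,4-dienal | CC(C)(C)[Si](C)(C)OC[C@@H](C)[C@@H](O[Si](C)(C)C(C)(C)C)[C@H](C)/C=C(CC)/C=C(\CC)C=O | intermediate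
19 | diethyl benzylphosphonate | CCOP(=O)(Cc1ccccc1)OCC | starting material
20 | bis-TBS ether of (2R,3S,4R,5E,7E,9E)-6,8-diethyl-2,4-dimethyl-10-phenyldeca-5,7,9-triene-1,3-diol | CC(C)(C)[Si](C)(C)OC[C@@H](C)[C@@H](O[Si](C)(C)C(C)(C)C)[C@H](C)/C=C(CC)/C=C(CC)/C=C/c1ccccc1 | intermediate
21 | (2R,3S,4R,5E,7E,9E)-3-[(tert-butyldimethylsilyl)oxy]-6,8-diethyl-2,4-dimethyl-10-phenyldeca-5,7,9-trien-1-ol | OC[C@@H](C)[C@@H](O[Si](C)(C)C(C)(C)C)[C@H](C)/C=C(CC)/C=C(CC)/C=C/c1ccccc1 | intermediate
22 | (2S,3S,4R,5E,7E,9E)-3-[(tert-butyldimethylsilyl)oxy]-6,8-diethyl-2,4-dimethyl-10-phenyldeca-5,7,9-trienal | O=C[C@@H](C)[C@@H](O[Si](C)(C)C(C)(C)C)[C@H](C)/C=C(CC)/C=C(CC)/C=C/c1ccccc1 | intermediate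
23 | (2E,4R,5S,6R,7E,9E,11E)-5-[(tert-butyldimethylsilyl)oxy]-2,8,10-triethyl-4,6-dimethyl-12-phenyldodeca-2,7,9,11-tetraenal | O=C/C(CC)=C/[C@@H](C)[C@@H](O[Si](C)(C)C(C)(C)C)[C@H](C)/C=C(CC)/C=C(CC)/C=C/c1ccccc1 | intermediate
24 | (1R,2S,3R,3aS,4S,5R,7aS)-2-[(tert-butyldimethylsilyl)oxy]-4,5,7-triethyl-1,3-dimethyl-5-[(E)-2-phenylethenyl]-2,3,3a,4,5,7a-hexahydro-1H-indene-4-carbaldehyde | CCC1=C[C@](/C=C/c2ccccc2)(CC)[C@@](CC)(C=O)[C@H]2[C@H]1[C@@H](C)[C@H](O[Si](C)(C)C(C)(C)C)[C@@H]2C | intermediate
25 | (1R,2S,3R,3aS,4S,5R,7aS)-4,5,7-triethyl-2-hydroxy-1,3-dimethyl-5-[(E)-2-phenylethenyl]-2,3,3a,4,5,7a-hexahydro-1H-indene-4-carbaldehyde | CCC1=C[C@](/C=C/c2ccccc2)(CC)[C@@](CC)(C=O)[C@H]2[C@H]1[C@@H](C)[C@H](O)[C@@H]2C | intermediate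
26 | (1R,3R,3aS,4S,5R,7aS)-4,5,7-triethyl-1,3-dimethyl-2-oxo-5-[(E)-2-phenylethenyl]-2,3,3a,4,5,7a-hexahydro-1H-indene-4-carbaldehyde | CCC1=C[C@](/C=C/c2ccccc2)(CC)[C@@](CC)(C=O)[C@H]2[C@H]1[C@@H](C)C(=O)[C@@H]2C | intermediate
27 | norspiculoic acid A, (1R,3R,3aS,4S,5R,7aS)-4,5,7-triethyl-1,3-dimethyl-2-oxo-5-[(E)-2-phenylethenyl]-2,3,3a,4,5,7a-hexahydro-1H-indene-4-carboxylic acid | CCC1=C[C@](/C=C/c2ccccc2)(CC)[C@@](CC)(C(=O)O)[C@H]2[C@H]1[C@@H](C)C(=O)[C@@H]2C | target

**Totals.** Total step count: 14. Longest linear sequence: 13 steps (steps 2 to 14, from compound 5).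

**Steps most likely to fail**

Step 12. The enal may be olefinated a second time before it cyclises, the cis-substituted diene may undergo a sigmatropic 1,5-hydrogen shift at 110 °C, or the cycloaddition may lose endo and facial discrimination at that temperature. The fallback sets out from 22 and comes back at 24, separating olefination from cycloaddition and using Lewis acid activation. Olefination of 22 with triethyl 2-phosphonobutanoate (LiCl, DBU, MeCN, 23 °C) should give the ethyl tetraenoate F1, whose ester dienophile should not cyclise at that temperature. Reduction with iBu2AlH (CH2Cl2, −78 °C) gives the allylic alcohol F2, and oxidation with MnO2 (CH2Cl2, 23 °C) gives enal 23, now isolated. Treatment with Me2AlCl (CH2Cl2, −78 °C to −20 °C) should then promote the cycloaddition to 24 at low temperature, where coordination of the formyl oxygen lowers the barrier and reinforces the endo preference.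

Step 4. Diastereofacial selectivity may be insufficient when it rests on the substrate alone. The fallback sets out from 9 and comes back at 16, using reagent control. A boron-mediated Evans syn-aldol reaction of 9 with (S)-4-benzyl-3-propanoyl-1,3-oxazolidin-2-one (Bu2BOTf, iPr2NEt, CH2Cl2, −78 °C to 0 °C) should give the aldol adduct F3 with the same anti,syn stereotriad. Silylation (TBSOTf, 2,6-lutidine, CH2Cl2) gives the imide silyl ether F4, reductive removal of the auxiliary with LiBH4 (THF, MeOH, 0 °C) gives the primary alcohol F5, and Dess–Martin oxidation gives 16.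

Step 8. Olefination of the hindered, conjugated aldehyde by the weakly nucleophilic formyl ylide may be sluggish, with loss of geometric purity or over-homologation on prolonged heating. The fallback sets out from 17 and comes back at 18, using a more nucleophilic phosphonate anion and a redox adjustment. Horner–Wadsworth–Emmons reaction of 17 with triethyl 2-phosphonobutanoate (NaH, THF, 0 °C to 23 °C) should give the ethyl dienoate F6, reduction with iBu2AlH (CH2Cl2, −78 °C) gives the dienol F7, and oxidation with MnO2 (CH2Cl2, 23 °C) gives 18.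

**Further compounds**

F1 | step 12 | ethyl (2E,4R,5S,6R,7E,9E,11E)-5-[(tert-butyldimethylsilyl)oxy]-2,8,10-triethyl-4,6-dimethyl-12-phenyldodeca-2,7,9,11-tetraenoate | CCOC(=O)/C(CC)=C/[C@@H](C)[C@@H](O[Si](C)(C)C(C)(C)C)[C@H](C)/C=C(CC)/C=C(CC)/C=C/c1ccccc1
F2 | step 12 | (2E,4R,5S,6R,7E,9E,11E)-5-[(tert-butyldimethylsilyl)oxy]-2,8,10-triethyl-4,6-dimethyl-12-phenyldodeca-2,7,9,11-tetraen-1-ol | OC/C(CC)=C/[C@@H](C)[C@@H](O[Si](C)(C)C(C)(C)C)[C@H](C)/C=C(CC)/C=C(CC)/C=C/c1ccccc1
F3 | step 4 | (4S)-4-benzyl-3-[(2S,3R,4R)-5-[(tert-butyldimethylsilyl)oxy]-3-hydroxy-2,4-dimethylpentanoyl]-1,3-oxazolidin-2-one | CC(C)(C)[Si](C)(C)OC[C@@H](C)[C@@H](O)[C@H](C)C(=O)N1[C@@H](Cc2ccccc2)COC1=O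
F4 | step 4 | (4S)-4-benzyl-3-[(2S,3R,4R)-3,5-bis[(tert-butyldimethylsilyl)oxy]-2,4-dimethylpentanoyl]-1,3-oxazolidin-2-one | CC(C)(C)[Si](C)(C)OC[C@@H](C)[C@@H](O[Si](C)(C)C(C)(C)C)[C@H](C)C(=O)N1[C@@H](Cc2ccccc2)COC1=O
F5 | step 4 | (2R,3S,4R)-3,5-bis[(tert-butyldimethylsilyl)oxy]-2,4-dimethylpentan-1-ol | CC(C)(C)[Si](C)(C)OC[C@@H](C)[C@@H](O[Si](C)(C)C(C)(C)C)[C@H](C)CO
F6 | step 8 | ethyl (2E,4E,6R,7S,8R)-7,9-bis[(tert-butyldimethylsilyl)oxy]-2,4-diethyl-6,8-dimethylnona-2,4-dienoate | CC(C)(C)[Si](C)(C)OC[C@@H](C)[C@@H](O[Si](C)(C)C(C)(C)C)[C@H](C)/C=C(CC)/C=C(\CC)C(=O)OCC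
F7 | step 8 | (2E,4E,6R,7S,8R)-7,9-bis[(tert-butyldimethylsilyl)oxy]-2,4-diethyl-6,8-dimethylnona-2,4-dien-1-ol | CC(C)(C)[Si](C)(C)OC[C@@H](C)[C@@H](O[Si](C)(C)C(C)(C)C)[C@H](C)/C=C(CC)/C=C(\CC)CO
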